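**Retrosynthetic overview**
1. Grevirobstol B ⇒ (O-demethylation, hydrogenation) ⇒ a 22-membered macrocyclic 1,13-diene. Chain atoms are numbered C1 (benzylic, on the dihydroxy ring B) to C16 (benzylic, on the monohydroxy ring A).
2. Key disconnection: the ring is opened at C13=C14 (ring-closing metathesis) and, in the same operation, at C1=C2 (ring-opening cross-metathesis). C2–C13 is simply opened cyclododecene, so the precursor shrinks to a small diaryl ether with a vinyl group on ring B and a but-3-enyl group on ring A.
3. Enabling feature: the tether is an unbranched, unfunctionalised (CH2)16 chain, so alkene positions leave no trace. Its ring-B end sits ortho to the diaryl ether oxygen, giving a 2-aryloxystyrene that is a Hoveyda-type Ru-loading site. The ortho (ring B) / meta (ring A) anchoring makes closure without insertion a strained 10-membered ring.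
4. Diaryl ether ⇒ Ullmann coupling of 2-bromo-3,5-dimethoxybenzaldehyde (formyl acts first as activator, later becomes the vinyl group) with 3-(but-3-enyl)-5-methoxyphenol. Both come from 3,5-dimethoxybenzyl building blocks.
5. Ring order: both benzene rings are bought. The only ring formed is the 22-membered macrocycle.

Key step: step 6

Remark: the target SMILES holds no stereocentre and no alkene, and a 22-membered ring is too large for stable planar chirality. The compound is therefore treated as achiral and no enantioselective step is needed.

**Step 1**
Reactants: 1 3,5-dimethoxybenzyl bromide; 2 allylmagnesium bromide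
Product: 3 1-(but-3-en-1-yl)-3,5-dimethoxybenzene
Conditions: THF/Et2O, 0 °C → rt
Reagents that add atoms: none
Why: Allyl Grignard reagents displace benzylic bromides cleanly (SN2-type Csp3–Csp3 coupling), which installs C16–C14 plus the terminal CH2 that is expelled later.

**Step 2**
Reactants: 3 1-(but-3-en-1-yl)-3,5-dimethoxybenzene
Product: 4 3-(but-3-en-1-yl)-5-methoxyphenol
Conditions: NaSEt, DMF, 130 °C; aq. HCl work-up
Reagents that add atoms: none
Why: Thiolate SN2 O-demethylation should stop after one methyl group because the phenoxide formed deactivates the second ether (the standard mono-demethylation of 5-alkylresorcinol dimethyl ethers), and the isolated terminal alkene is not acidic enough to migrate.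

**Step 3**
Reactants: 5 3,5-dimethoxybenzaldehyde
Product: 6 2-bromo-3,5-dimethoxybenzaldehyde
Conditions: NBS, MeCN, 0 °C → rt
Reagents that add atoms: N-bromosuccinimide, O=C1CCC(=O)N1Br
Why: Electrophilic aromatic bromination should go to C2, which is ortho/para to the two methoxy groups and less crowded than C4 between them.

**Step 4**
Reactants: 4 3-(but-3-en-1-yl)-5-methoxyphenol; 6 2-bromo-3,5-dimethoxybenzaldehyde
Product: 7 2-[3-(but-3-en-1-yl)-5-methoxyphenoxy]-3,5-dimethoxybenzaldehyde
Conditions: CuI (10 mol%), N,N-dimethylglycine·HCl (30 mol%), Cs2CO3, dioxane, 100 °C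
Reagents that add atoms: none
Why: This is a ligand-accelerated Ullmann diaryl ether coupling in which the ortho-formyl group activates the hindered C–Br bond, and the aldehyde (non-enolisable) and the homoallylic alkene tolerate carbonate base.

**Step 5**
Reactants: 7 2-[3-(but-3-en-1-yl)-5-methoxyphenoxy]-3,5-dimethoxybenzaldehyde
Product: 8 1-ethenyl-2-[3-(but-3-en-1-yl)-5-methoxyphenoxy]-3,5-dimethoxybenzene
Conditions: MePPh3Br, KOtBu, THF, 0 °C → rt
Reagents that add atoms: methyltriphenylphosphonium bromide, C[P+](c1ccccc1)(c1ccccc1)c1ccccc1.[Br-]
Why: Wittig methylenation of a non-enolisable aryl aldehyde is reliable and creates the 2-aryloxystyrene unit that carries C1.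

**Step 6**
Reactants: 8 1-ethenyl-2-[3-(but-3-en-1-yl)-5-methoxyphenoxy]-3,5-dimethoxybenzene; 9 cyclododecene (commercial cis/trans mixture, 1.1 equiv)
Product: 11 (1E,13E)-macrocyclic diene (tri-O-methyl-1,2,13,14-tetradehydrogrevirobstol B), via ring-opened triene 10 (not isolated)
Conditions: Hoveyda–Grubbs II (10 mol% in two portions), 1,4-benzoquinone (20 mol%), toluene (2 mM), 60 °C, Ar sparge
Reagents that add atoms: none
Why: Proposed new method: a ruthenium methylidene is expected to load onto the vinyl group of ring B, whose position ortho to the diaryl ether oxygen gives a labile five-membered O→Ru chelated benzylidene of the Hoveyda type, and this carbene opens cyclododecene by [2+2] cycloaddition/cycloreversion, which forms C1=C2 and carries the metal to C13 (methylidene-capped resting form: triene 10). The C13 alkylidene then meets the terminal alkene of the butenyl arm on ring A in a ring-closing metathesis that forms C13=C14, closes the 22-membered ring end to end and expels the two terminal CH2 groups as ethylene, which the argon stream removes. The closest known reaction types are ring-expansion metathesis (ring-opening/cross/ring-closing cascade) of acyclic bis-acrylates with cycloalkenes up to cyclododecene and the ring-opening/ring-closing metathesis of styrenyl ethers; what has not been shown is insertion of an unstrained cycloalkene into a diene made of a styrene and an unactivated 1-alkene. No stereocentre is formed, and the E/Z geometry of both new alkenes (E expected to prevail) is erased in step 7. The step needs exactly one C12 insertion and no direct or intermolecular closure: direct closure of 8 would give a strained 10-membered ortho,meta-cyclophane and is shut off, while near-equimolar 9, millimolar dilution and reversibility should drain oligomers and double-insertion rings into the smallest strain-free ring 11, and because the conjugated, ortho-substituted C1=C2 link re-enters metathesis far more slowly than the dialkyl alkene, this error correction also runs through opening and closing of C13=C14. Benzoquinone is added to suppress Ru–H alkene migration, which would otherwise shorten the chain.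

**Step 7**
Reactants: 11 (1E,13E)-macrocyclic diene
Product: 12 tri-O-methylgrevirobstol B
Conditions: H2 (1 atm), 10% Pd/C, EtOAc, rt
Reagents that add atoms: none
Why: Heterogeneous catalytic hydrogenation saturates both disubstituted alkenes whatever their geometry, while aryl methyl ethers and the diaryl ether are inert.

**Step 8**
Reactants: 12 tri-O-methylgrevirobstol B
Product: 13 grevirobstol B
Conditions: BBr3, CH2Cl2, −78 °C → rt; then H2O
Reagents that add atoms: none
Why: BBr3 cleaves aryl methyl ethers by bromide attack on the methyl carbon of the boron-complexed ether, a path closed to the diaryl ether, whose oxygen carries only sp2 carbons.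

**Compound list**
1 | 3,5-dimethoxybenzyl bromide | COc1cc(CBr)cc(OC)c1 | starting material
2 | allylmagnesium bromide | C=CC[Mg]Br | starting material
3 | 1-(but-3-en-1-yl)-3,5-dimethoxybenzene | COc1cc(CCC=C)cc(OC)c1 | intermediate
4 | 3-(but-3-en-1-yl)-5-methoxyphenol | COc1cc(O)cc(CCC=C)c1 | intermediate
5 | 3,5-dimethoxybenzaldehyde | COc1cc(C=O)cc(OC)c1 | starting material
6 | 2-bromo-3,5-dimethoxybenzaldehyde | COc1cc(OC)c(Br)c(C=O)c1 | intermediate
7 | 2-[3-(but-3-en-1-yl)-5-methoxyphenoxy]-3,5-dimethoxybenzaldehyde | COc1cc(CCC=C)cc(Oc2c(OC)cc(OC)cc2C=O)c1 | intermediate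
8 | 1-ethenyl-2-[3-(but-3-en-1-yl)-5-methoxyphenoxy]-3,5-dimethoxybenzene | COc1cc(CCC=C)cc(Oc2c(OC)cc(OC)cc2C=C)c1 | intermediate
9 | cyclododecene (cis/trans mixture; geometry lost on ring opening) | C1=CCCCCCCCCCC1 | starting material
10 | 2-[3-(but-3-en-1-yl)-5-methoxyphenoxy]-3,5-dimethoxy-1-[(1E)-tetradeca-1,13-dien-1-yl]benzene (not isolated) | COc1cc(CCC=C)cc(Oc2c(OC)cc(OC)cc2/C=C/CCCCCCCCCCC=C)c1 | intermediate
11 | (1E,13E)-macrocyclic diene, tri-O-methyl-1,2,13,14-tetradehydrogrevirobstol B (22-membered ring, C1=C2 conjugated with ring B, C13=C14 three carbons from ring A) | COc1cc2cc(c1)Oc1c(OC)cc(OC)cc1/C=C/CCCCCCCCCC/C=C/CC2 | intermediate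
12 | tri-O-methylgrevirobstol B | COc1cc2cc(c1)Oc1c(OC)cc(OC)cc1CCCCCCCCCCCCCCCC2 | intermediate
13 | grevirobstol B | Oc1cc2cc(c1)Oc1c(O)cc(O)cc1CCCCCCCCCCCCCCCC2 | target

**Step count**
Total step count: 8.
Longest linear sequence: 7 (steps 1, 2, 4, 5, 6, 7, 8).

**Steps most likely to fail**

Step 6.
- What may go wrong: insertion of more than one C12 unit, oligomerisation through the two alkene ends, sluggish opening of the unstrained cycloalkene, or sequestration of ruthenium by the chelating styrene may outrun the wanted closure.
- Fallback (known chemistry only), from aldehyde 7 back to the route at 12: 12-bromododecan-1-ol and PPh3 (MeCN, reflux) would give (12-hydroxydodecyl)triphenylphosphonium bromide F1.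
- Its ylide (2 equiv NaHMDS, THF, −78 °C → rt) would convert 7 into the (Z)-alkenol F2.
- Dess–Martin oxidation would give the aldehyde F3, and Wittig methylenation the (Z)-triene F4, in which the whole C1–C13 arm is already in place.
- An ordinary high-dilution ring-closing metathesis (Grubbs II, CH2Cl2, reflux) of the two terminal alkenes would close the same C13=C14 bond to give the (1Z,13E)-macrocyclic diene F5. Hydrogenation as in step 7 then leads to 12.

Step 4.
- What may go wrong: slow oxidative addition at the electron-rich, doubly ortho-substituted bromide, with competing protodebromination, may stall the coupling.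
- Fallback, from 5 back to the route at 7: electrophilic fluorination (Selectfluor, MeCN) would give 2-fluoro-3,5-dimethoxybenzaldehyde F6.
- The metal-free addition–elimination (SNAr via a Meisenheimer adduct stabilised by the ortho-formyl group) of phenol 4 on F6 (K2CO3, DMSO, 120 °C) would then deliver 7.

Step 2.
- What may go wrong: loss of both methyl groups, or thiol addition to the terminal alkene at high temperature, may erode the differentiation of the two oxygens.
- Fallback, from 3 back to the route at 7: the oxygens are differentiated at the coupling stage instead. Exhaustive demethylation (BBr3, CH2Cl2, −78 → 0 °C) would give 5-(but-3-en-1-yl)benzene-1,3-diol F7.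
- Used in excess, F7 would be mono-arylated with 6 under the conditions of step 4 to give the phenol 2-[3-(but-3-en-1-yl)-5-hydroxyphenoxy]-3,5-dimethoxybenzaldehyde F8. O-methylation (MeI, K2CO3, acetone) then gives 7.

**Further compounds**
F1 | step 6 | (12-hydroxydodecyl)triphenylphosphonium bromide | OCCCCCCCCCCCC[P+](c1ccccc1)(c1ccccc1)c1ccccc1.[Br-]
F2 | step 6 | (12Z)-13-{2-[3-(but-3-en-1-yl)-5-methoxyphenoxy]-3,5-dimethoxyphenyl}tridec-12-en-1-ol | COc1cc(CCC=C)cc(Oc2c(OC)cc(OC)cc2/C=C\CCCCCCCCCCCO)c1
F3 | step 6 | (12Z)-13-{2-[3-(but-3-en-1-yl)-5-methoxyphenoxy]-3,5-dimethoxyphenyl}tridec-12-enal | COc1cc(CCC=C)cc(Oc2c(OC)cc(OC)cc2/C=C\CCCCCCCCCCC=O)c1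
F4 | step 6 | 2-[3-(but-3-en-1-yl)-5-methoxyphenoxy]-3,5-dimethoxy-1-[(1Z)-tetradeca-1,13-dien-1-yl]benzene | COc1cc(CCC=C)cc(Oc2c(OC)cc(OC)cc2/C=C\CCCCCCCCCCC=C)c1
F5 | step 6 | (1Z,13E)-macrocyclic diene (C1=C2 geometric isomer of 11) | COc1cc2cc(c1)Oc1c(OC)cc(OC)cc1/C=C\CCCCCCCCCC/C=C/CC2
F6 | step 4 | 2-fluoro-3,5-dimethoxybenzaldehyde | COc1cc(OC)c(F)c(C=O)c1
F7 | step 2 | 5-(but-3-en-1-yl)benzene-1,3-diol | Oc1cc(O)cc(CCC=C)c1
F8 | step 2 | 2-[3-(but-3-en-1-yl)-5-hydroxyphenoxy]-3,5-dimethoxybenzaldehyde | Oc1cc(CCC=C)cc(Oc2c(OC)cc(OC)cc2C=O)c1
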